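**Retrosynthetic overview** (drimane numbering: ring A = C1–C5, C10; ring B = C5–C10; C11 on C9; C12 on C8)

1. Target 25 is unmasked last from 24 (acid cleaves the C11 tert-butyl ester and the C12 diethyl acetal); 24 comes from Yamaguchi esterification of 6β-alcohol 19 with trienoic acid 22, and 19 from Luche reduction of 6-ketone 18.
2. Ring B is made in one operation: a tandem Michael–Dieckmann annulation of ynoate 14 (C6, C7, C8, C12) onto ring A lactone 10 forms C8–C9 and then C5–C6 (bridged keto-lactone 16); hydrolysis and decarboxylation of the bridge give 18.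
3. Enabling feature: on ring B the C9 oxygen and the C5 hydrogen are both α and axial, 1,3 to each other across C10. A one-carbon carbonyl can therefore span O9 and C5 as a cis-fused γ-lactone on ring A; this temporary ring makes C9–H and C5–H enolisable, sends C8 to the β-face of C9, and leaves as CO2 to expose the 9α-hydroxyl and the 5α-hydrogen.
4. Lactone 10 comes from keto ester 1 by CBS reduction, glycolate Ireland–Claisen rearrangement (C9–C10 bond and the C10 quaternary centre by chirality transfer), hydrogenation and lactonisation.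
5. Ring order: ring A (purchased), temporary γ-lactone, ring B (key step), lactone excised.

Key step: step 7

Remark: the target is handled as the open 9-hydroxy 11-acid 12-aldehyde that is drawn (its cyclic lactol tautomer would interconvert with it and needs no extra step), and keto ester 1 is assumed to be purchasable.

**Step 1**
Reactants: 1 ethyl 2,6,6-trimethyl-4-oxocyclohex-2-ene-1-carboxylate (racemic)
Product: 2 ethyl (4S)-4-hydroxy-2,6,6-trimethylcyclohex-2-ene-1-carboxylate (both C1 epimers)
Conditions: (R)-2-methyl-CBS-oxazaborolidine (cat.), catecholborane, toluene, −78 °C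
Reagents that add atoms: none
Why: Corey–Bakshi–Shibata 1,2-reduction of the enone, in which the catalyst should tell the alkenyl flank of the carbonyl (large) from the methylene flank (small) and give the (4S)-carbinol in both C1 epimers, the only stereochemical information that is carried forward.

**Step 2**
Reactants: 2 ethyl (4S)-4-hydroxy-2,6,6-trimethylcyclohex-2-ene-1-carboxylate; 3 (benzyloxy)acetyl chloride
Product: 4 ethyl (4S)-4-{[(benzyloxy)acetyl]oxy}-2,6,6-trimethylcyclohex-2-ene-1-carboxylate
Conditions: pyridine, DMAP (cat.), CH2Cl2, 0 °C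
Reagents that add atoms: none
Why: DMAP-catalysed O-acylation of a secondary allylic alcohol, which does not touch the carbinol centre.

**Step 3**
Reactants: 4 ethyl (4S)-4-{[(benzyloxy)acetyl]oxy}-2,6,6-trimethylcyclohex-2-ene-1-carboxylate
Product: 7 2-(benzyloxy)-2-[(1S)-6-(ethoxycarbonyl)-1,5,5-trimethylcyclohex-2-en-1-yl]acetic acid (epimers at the ring CH and at the side-chain CH), via silyl ketene acetal 5 (not isolated), via trimethylsilyl ester 6 (not isolated)
Conditions: LiN(SiMe3)2, Me3SiCl, THF, −78 → 60 °C; 1 M HCl work-up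
Reagents that add atoms: none
Why: Ireland–Claisen rearrangement of the chelated glycolate enolate, a suprafacial [3,3] shift that forms the new C–C bond on the ring face that carried the C4 oxygen, so the (4S)-carbinol should become the (S)-quaternary carbon (later C10); the two epimerisable centres are inconsequential.

**Step 4**
Reactants: 7 2-(benzyloxy)-2-[(1S)-6-(ethoxycarbonyl)-1,5,5-trimethylcyclohex-2-en-1-yl]acetic acid
Product: 8 tert-butyl 2-(benzyloxy)-2-[(1S)-6-(ethoxycarbonyl)-1,5,5-trimethylcyclohex-2-en-1-yl]acetate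
Conditions: tert-butyl 2,2,2-trichloroacetimidate, BF3·OEt2 (cat.), CH2Cl2–cyclohexane, 23 °C
Reagents that add atoms: tert-butyl 2,2,2-trichloroacetimidate, CC(C)(C)OC(=N)C(Cl)(Cl)Cl
Why: acid-catalysed tert-butylation of the carboxylic acid by the imidate, with no stereocentre involved.

**Step 5**
Reactants: 8 tert-butyl 2-(benzyloxy)-2-[(1S)-6-(ethoxycarbonyl)-1,5,5-trimethylcyclohex-2-en-1-yl]acetate
Product: 10 tert-butyl (3aS,7aR)-3a,7,7-trimethyl-1-oxo-1,3,3a,4,5,6,7,7a-octahydro-2-benzofuran-3-carboxylate (cis-fused; C3 epimers), via hydroxy diester 9 (not isolated)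
Conditions: H2 (1 atm), Pd/C, EtOAc, 23 °C; then KOtBu (0.2 equiv), THF, 50 °C
Reagents that add atoms: none
Why: catalytic hydrogenation saturates the ring alkene and removes the benzyl ether, then base-mediated epimerisation at the ring ester α-carbon and lactonisation should funnel the material into the cis-fused γ-lactone, the preferred fusion for a hydrindane-type lactone with an angular methyl group.

**Step 6**
Reactants: 11 3,3-diethoxyprop-1-yne; 12 ethyl chloroformate
Product: 14 ethyl 4,4-diethoxybut-2-ynoate, via lithium acetylide 13 (not isolated)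
Conditions: n-BuLi, THF, −78 °C; then 12, −78 → 0 °C
Reagents that add atoms: none
Why: C-acylation of a lithium acetylide with a chloroformate (alkynoate synthesis), with no stereocentre.

**Step 7**
Reactants: 10 tert-butyl (3aS,7aR)-3a,7,7-trimethyl-1-oxo-1,3,3a,4,5,6,7,7a-octahydro-2-benzofuran-3-carboxylate; 14 ethyl 4,4-diethoxybut-2-ynoate
Product: 16 bridged keto-lactone (5R,9S,10S): 11-tert-butyl ester of 5α-carboxy-12,12-diethoxy-9α-hydroxy-6-oxodrim-7-en-11-oic acid with the 5α-carboxyl lactonised onto the 9α-oxygen, via Michael adduct 15 (not isolated)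
Conditions: LiN(SiMe3)2 (1.1 equiv), THF, −78 °C; then 14, −78 → 0 °C; AcOH quench
Reagents that add atoms: none
Why: Tandem Michael addition–Dieckmann condensation (Michael–Claisen annulation), the known way to build a cyclohexenone from an ester enolate and an alkynoate: the base removes the more acidic C9–H (α to the tert-butyl ester and to the lactone oxygen), the enolate adds to the β-carbon of 14 (C8–C9), the allenolate is protonated at C7 by the hexamethyldisilazane just formed, and the regenerated base enolises the lactone at C5, which attacks the ethyl ester (C5–C6) with loss of ethoxide. Ring B closes in this acylation as a 6-(enolexo)-exo-trig cyclisation and gives a bicyclo[3.2.1] keto-lactone whose carbonyl bridge spans the two axial α-positions at C5 and C9. C9 is set in the conjugate addition, where the enolate of the cis-fused lactone should be attacked on its convex face (syn to the angular methyl, anti to the ring A methylene C1), which is the configuration of the target. The C5 quaternary centre is fixed by the lactone, because C6 can reach C5 only on the face that already carries C8. The step needs conjugate rather than carbonyl addition (a hindered soft enolate meeting an unhindered sp carbon) and protonation of the allenolate anti to C9 so that the ester ends cis to C9 (the proton donor passes the smaller diethoxymethyl group). It also needs C-acylation at the congested C5, which is intramolecular and is kept from reversing by a cold quench, since the product has no acidic proton.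

**Step 8**
Reactants: 16 bridged keto-lactone
Product: 18 tert-butyl (1S,4aS,8aS)-2-(diethoxymethyl)-1-hydroxy-5,5,8a-trimethyl-4-oxo-1,4,4a,5,6,7,8,8a-octahydronaphthalene-1-carboxylate, via keto acid 17 (not isolated)
Conditions: LiOH, THF–H2O, 0 → 23 °C; then AcOH, 40 °C
Reagents that add atoms: none
Why: saponification of the strained bridged lactone by acyl–oxygen cleavage (the oxygen stays on C9 as the 9α-hydroxyl) and decarboxylation of the β-keto acid, after which C5, now α to the C6 ketone, should equilibrate through the dienol to the trans-fused 5α-H epimer.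

**Step 9**
Reactants: 18 tert-butyl (1S,4aS,8aS)-2-(diethoxymethyl)-1-hydroxy-5,5,8a-trimethyl-4-oxo-1,4,4a,5,6,7,8,8a-octahydronaphthalene-1-carboxylate
Product: 19 tert-butyl (1S,4R,4aS,8aS)-2-(diethoxymethyl)-1,4-dihydroxy-5,5,8a-trimethyl-1,4,4a,5,6,7,8,8a-octahydronaphthalene-1-carboxylate
Conditions: NaBH4, CeCl3·7H2O, MeOH, −40 °C
Reagents that add atoms: none
Why: Luche 1,2-reduction of the enone, in which hydride should enter from the α-face because the β-face of C6 is screened by the axial methyl groups on C10 and C4, giving the axial 6β-alcohol.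

**Step 10**
Reactants: 20 (2E,4E)-hexa-2,4-dienal; 21 malonic acid
Product: 22 (2E,4E,6E)-octa-2,4,6-trienoic acid
Conditions: pyridine, piperidine (cat.), 90 °C
Reagents that add atoms: none
Why: Knoevenagel condensation with decarboxylation (Doebner modification), which should give the new double bond as the (E)-isomer.

**Step 11**
Reactants: 19 tert-butyl (1S,4R,4aS,8aS)-2-(diethoxymethyl)-1,4-dihydroxy-5,5,8a-trimethyl-1,4,4a,5,6,7,8,8a-octahydronaphthalene-1-carboxylate; 22 (2E,4E,6E)-octa-2,4,6-trienoic acid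
Product: 24 tert-butyl (1S,4R,4aS,8aS)-2-(diethoxymethyl)-1-hydroxy-5,5,8a-trimethyl-4-{[(2E,4E,6E)-octa-2,4,6-trienoyl]oxy}-1,4,4a,5,6,7,8,8a-octahydronaphthalene-1-carboxylate, via mixed anhydride 23 (not isolated)
Conditions: 2,4,6-trichlorobenzoyl chloride, Et3N, THF, 23 °C; then 19, DMAP, toluene, 40 °C
Reagents that add atoms: none
Why: Yamaguchi esterification, in which only the secondary 6β-hydroxyl should be acylated (the tertiary C9 hydroxyl is too hindered) and C6 keeps its configuration because its C–O bond is not broken.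

**Step 12**
Reactants: 24 tert-butyl (1S,4R,4aS,8aS)-2-(diethoxymethyl)-1-hydroxy-5,5,8a-trimethyl-4-{[(2E,4E,6E)-octa-2,4,6-trienoyl]oxy}-1,4,4a,5,6,7,8,8a-octahydronaphthalene-1-carboxylate
Product: 25 ustusoic acid B
Conditions: CF3CO2H, CH2Cl2, H2O, 0 → 23 °C
Reagents that add atoms: water, O
Why: acidolysis of the tert-butyl ester (loss of isobutene) and hydrolysis of the diethyl acetal in one operation, with no stereocentre affected.

**Compound list**

1 | ethyl 2,6,6-trimethyl-4-oxocyclohex-2-ene-1-carboxylate (racemic) | CCOC(=O)C1C(C)=CC(=O)CC1(C)C | starting material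
2 | ethyl (4S)-4-hydroxy-2,6,6-trimethylcyclohex-2-ene-1-carboxylate (both C1 epimers) | CCOC(=O)C1C(C)=C[C@@H](O)CC1(C)C | intermediate
3 | (benzyloxy)acetyl chloride | O=C(Cl)COCc1ccccc1 | starting material
4 | ethyl (4S)-4-{[(benzyloxy)acetyl]oxy}-2,6,6-trimethylcyclohex-2-ene-1-carboxylate | CCOC(=O)C1C(C)=C[C@@H](OC(=O)COCc2ccccc2)CC1(C)C | intermediate
5 | trimethylsilyl ketene acetal of 4 (silyloxy and benzyloxy groups cis on the new C=C) | CCOC(=O)C1C(C)=C[C@@H](O/C(O[Si](C)(C)C)=C/OCc2ccccc2)CC1(C)C | intermediate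
6 | trimethylsilyl 2-(benzyloxy)-2-[(1S)-6-(ethoxycarbonyl)-1,5,5-trimethylcyclohex-2-en-1-yl]acetate | C[Si](C)(C)OC(=O)C(OCc1ccccc1)[C@@]1(C)C=CCC(C)(C)C1C(=O)OCC | intermediate
7 | 2-(benzyloxy)-2-[(1S)-6-(ethoxycarbonyl)-1,5,5-trimethylcyclohex-2-en-1-yl]acetic acid (epimers at ring CH and side-chain CH) | OC(=O)C(OCc1ccccc1)[C@@]1(C)C=CCC(C)(C)C1C(=O)OCC | intermediate
8 | tert-butyl 2-(benzyloxy)-2-[(1S)-6-(ethoxycarbonyl)-1,5,5-trimethylcyclohex-2-en-1-yl]acetate | CC(C)(C)OC(=O)C(OCc1ccccc1)[C@@]1(C)C=CCC(C)(C)C1C(=O)OCC | intermediate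
9 | tert-butyl 2-[(1S)-2-(ethoxycarbonyl)-1,3,3-trimethylcyclohexyl]-2-hydroxyacetate | CC(C)(C)OC(=O)C(O)[C@@]1(C)CCCC(C)(C)C1C(=O)OCC | intermediate
10 | tert-butyl (3aS,7aR)-3a,7,7-trimethyl-1-oxo-1,3,3a,4,5,6,7,7a-octahydro-2-benzofuran-3-carboxylate (cis-fused; C3 epimers) | CC(C)(C)OC(=O)C1OC(=O)[C@@H]2C(C)(C)CCC[C@]12C | intermediate
11 | 3,3-diethoxyprop-1-yne | C#CC(OCC)OCC | starting material
12 | ethyl chloroformate | CCOC(=O)Cl | starting material
13 | lithium 3,3-diethoxyprop-1-yn-1-ide | [Li+].[C-]#CC(OCC)OCC | intermediate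
14 | ethyl 4,4-diethoxybut-2-ynoate | CCOC(=O)C#CC(OCC)OCC | intermediate
15 | tert-butyl (3S,3aS,7aR)-3-[(E)-1,1-diethoxy-4-ethoxy-4-oxobut-2-en-2-yl]-3a,7,7-trimethyl-1-oxo-1,3,3a,4,5,6,7,7a-octahydro-2-benzofuran-3-carboxylate (ethyl ester cis to the lactone carbon) | CCOC(=O)/C=C(/C(OCC)OCC)[C@@]1(C(=O)OC(C)(C)C)OC(=O)[C@@H]2C(C)(C)CCC[C@]12C | intermediate
16 | bridged keto-lactone (5R,9S,10S): 11-tert-butyl ester of 5α-carboxy-12,12-diethoxy-9α-hydroxy-6-oxodrim-7-en-11-oic acid with the 5α-carboxyl lactonised onto the 9α-oxygen | O=C1C=C(C(OCC)OCC)[C@@]2(C(=O)OC(C)(C)C)OC(=O)[C@@]13C(C)(C)CCC[C@]23C | intermediate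
17 | 5α-carboxy-12,12-diethoxy-9α-hydroxy-6-oxodrim-7-en-11-oic acid 11-tert-butyl ester | O=C1C=C(C(OCC)OCC)[C@](O)(C(=O)OC(C)(C)C)[C@@]2(C)CCCC(C)(C)[C@]12C(=O)O | intermediate
18 | tert-butyl (1S,4aS,8aS)-2-(diethoxymethyl)-1-hydroxy-5,5,8a-trimethyl-4-oxo-1,4,4a,5,6,7,8,8a-octahydronaphthalene-1-carboxylate | O=C1C=C(C(OCC)OCC)[C@](O)(C(=O)OC(C)(C)C)[C@@]2(C)CCCC(C)(C)[C@H]12 | intermediate
19 | tert-butyl (1S,4R,4aS,8aS)-2-(diethoxymethyl)-1,4-dihydroxy-5,5,8a-trimethyl-1,4,4a,5,6,7,8,8a-octahydronaphthalene-1-carboxylate | O[C@@H]1C=C(C(OCC)OCC)[C@](O)(C(=O)OC(C)(C)C)[C@@]2(C)CCCC(C)(C)[C@H]12 | intermediate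
20 | (2E,4E)-hexa-2,4-dienal | C/C=C/C=C/C=O | starting material
21 | malonic acid | OC(=O)CC(=O)O | starting material
22 | (2E,4E,6E)-octa-2,4,6-trienoic acid | C/C=C/C=C/C=C/C(=O)O | intermediate
23 | (2E,4E,6E)-octa-2,4,6-trienoic 2,4,6-trichlorobenzoic anhydride | C/C=C/C=C/C=C/C(=O)OC(=O)c1c(Cl)cc(Cl)cc1Cl | intermediate
24 | tert-butyl (1S,4R,4aS,8aS)-2-(diethoxymethyl)-1-hydroxy-5,5,8a-trimethyl-4-{[(2E,4E,6E)-octa-2,4,6-trienoyl]oxy}-1,4,4a,5,6,7,8,8a-octahydronaphthalene-1-carboxylate | C/C=C/C=C/C=C/C(=O)O[C@@H]1C=C(C(OCC)OCC)[C@](O)(C(=O)OC(C)(C)C)[C@@]2(C)CCCC(C)(C)[C@H]12 | intermediate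
25 | ustusoic acid B, (1S,4R,4aS,8aS)-2-formyl-1-hydroxy-5,5,8a-trimethyl-4-{[(2E,4E,6E)-octa-2,4,6-trienoyl]oxy}-1,4,4a,5,6,7,8,8a-octahydronaphthalene-1-carboxylic acid | C/C=C/C=C/C=C/C(=O)O[C@@H]1C=C(C=O)[C@](O)(C(=O)O)[C@@]2(C)CCCC(C)(C)[C@H]12 | target

**Step count and risks**

Total step count: 12. Longest linear sequence: 10 steps (1, 2, 3, 4, 5, 7, 8, 9, 11, 12).

Steps most likely to fail:

Step 7. The acylation of the congested C5 enolate by the conjugated ethyl ester may not compete with simple proton quench, and the ethoxide set free may reopen the bridged product. Poor facial selectivity in the conjugate addition is the second danger. The fallback sets out from 10 and comes back at 16; it makes the two bonds in separate operations with a stronger acylating group. Acetylide 13 is acylated with allyl chloroformate to allyl 4,4-diethoxybut-2-ynoate F1. Conjugate addition of the enolate of 10 (LiN(SiMe3)2, THF, −78 °C, cold quench) gives the allyl ester analogue of the Michael adduct F2. Pd(PPh3)4 and morpholine free the enoic acid F3, and 1,1'-carbonyldiimidazole converts it into the acyl imidazole F4. LiN(SiMe3)2 at −78 °C then effects the intramolecular C-acylation of the lactone enolate to 16.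

Step 8. Hydroxide may add to the C6 ketone and cleave the C5–C6 bond by retro-Claisen fragmentation instead of saponifying the lactone. The fallback sets out from 16 and comes back at 17; it removes the ketone before the hydrolysis. Luche reduction of 16 gives the 6-hydroxy bridged lactone F5, LiOH opens the lactone to the 6-hydroxy acid F6, and Dess–Martin oxidation returns keto acid 17, which decarboxylates to 18.

Step 3. The base may enolise the ring ester at its allylic α-carbon and move the double bond out of the allylic ester, or the [3,3] shift onto the hindered trisubstituted alkene may be too slow. The fallback sets out from 2 and comes back at 9; it forms the quaternary centre without strong base and adds the C9 oxygen afterwards. Johnson–Claisen rearrangement of 2 (MeC(OEt)3, EtCO2H cat., 140 °C) gives ethyl 2-[(1S)-6-(ethoxycarbonyl)-1,5,5-trimethylcyclohex-2-en-1-yl]acetate F7. Hydrogenation (H2, Pd/C) gives the saturated diethyl diester F8. LiOH saponifies only the unhindered side-chain ester to the side-chain acid F9, which is converted with the imidate of step 4 into the tert-butyl ester F10. Side-chain enolate formation (LiN(iPr)2, THF, −78 °C) and oxidation with 2-(phenylsulfonyl)-3-phenyloxaziridine give hydroxy diester 9, which lactonises to 10 under the base of step 5.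

**Further compounds**

F1 | step 7 | allyl 4,4-diethoxybut-2-ynoate | C=CCOC(=O)C#CC(OCC)OCC
F2 | step 7 | allyl ester analogue of Michael adduct 15 | C=CCOC(=O)/C=C(/C(OCC)OCC)[C@@]1(C(=O)OC(C)(C)C)OC(=O)[C@@H]2C(C)(C)CCC[C@]12C
F3 | step 7 | enoic acid from F2 | OC(=O)/C=C(/C(OCC)OCC)[C@@]1(C(=O)OC(C)(C)C)OC(=O)[C@@H]2C(C)(C)CCC[C@]12C
F4 | step 7 | acyl imidazole of F3 | O=C(n1ccnc1)/C=C(/C(OCC)OCC)[C@@]1(C(=O)OC(C)(C)C)OC(=O)[C@@H]2C(C)(C)CCC[C@]12C
F5 | step 8 | 6-hydroxy analogue of bridged lactone 16 (C6 epimers) | OC1C=C(C(OCC)OCC)[C@@]2(C(=O)OC(C)(C)C)OC(=O)[C@@]13C(C)(C)CCC[C@]23C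
F6 | step 8 | 5α-carboxy-12,12-diethoxy-6,9α-dihydroxydrim-7-en-11-oic acid 11-tert-butyl ester (C6 epimers) | OC1C=C(C(OCC)OCC)[C@](O)(C(=O)OC(C)(C)C)[C@@]2(C)CCCC(C)(C)[C@]12C(=O)O
F7 | step 3 | ethyl 2-[(1S)-6-(ethoxycarbonyl)-1,5,5-trimethylcyclohex-2-en-1-yl]acetate | CCOC(=O)C[C@@]1(C)C=CCC(C)(C)C1C(=O)OCC
F8 | step 3 | ethyl 2-[2-(ethoxycarbonyl)-1,3,3-trimethylcyclohexyl]acetate (quaternary carbon as in 7) | CCOC(=O)C[C@@]1(C)CCCC(C)(C)C1C(=O)OCC
F9 | step 3 | 2-[2-(ethoxycarbonyl)-1,3,3-trimethylcyclohexyl]acetic acid (quaternary carbon as in 7) | OC(=O)C[C@@]1(C)CCCC(C)(C)C1C(=O)OCC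
F10 | step 3 | tert-butyl 2-[2-(ethoxycarbonyl)-1,3,3-trimethylcyclohexyl]acetate (quaternary carbon as in 7) | CC(C)(C)OC(=O)C[C@@]1(C)CCCC(C)(C)C1C(=O)OCC
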